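At the last reading of Saturday's run, 2.50 min, the starting material stood at 21.2%, having fallen from 23.3% since 1.00 min, whereas in Friday's run, with reagent in excess, it went down to 0.5%.

| flask | starting material | reagent | free catalyst | remark | time |
|---|---|---|---|---|---|
| Friday's | 0.12 M | 0.15 M | 5 mM | run made earlier |  |
| Saturday's | 0.19 M | 0.15 M | 5 mM | run made earlier |  |
| flask | 0.25 M | 0.150 M | 5.0 mM |  | 3.0 min |

| run | time / min | target / % | starting material / % |
|---|---|---|---|
| Friday's | 0.167 | 33.1 | 59.7 |
| Friday's | 0.250 | 43.1 | 45.2 |
| Friday's | 0.500 | 46.9 | 20.9 |
| Friday's | 1.00 | 29.7 | 4.4 |
| Friday's | 2.50 | 7.0 | 0.5 |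
| Saturday's | 0.167 | 27.4 | 68.7 |
| Saturday's | 0.250 | 33.3 | 56.7 |
| Saturday's | 0.500 | 37.5 | 35.7 |
| Saturday's | 1.00 | 23.4 | 23.3 |
| Saturday's | 2.50 | 4.3 | 21.2 |

(standard deviation of a reading: 0.5 percentage points)

- steps that have been proposed: reagent + free catalyst <-> catalyst intermediate A; catalyst intermediate B -> catalyst intermediate C; target <-> isomer of the product; starting material + catalyst intermediate A -> catalyst intermediate B; catalyst intermediate C -> free catalyst + target

- the moment within 3.0 min at which there is most target
- the amount of target, in percent of the starting material charged, at that time

I therefore worked with the fraction left, one minus reagent charged over starting material charged: the part of the starting material that stays unreacted if each reagent takes one starting material. For Saturday's run it came to 21.1%, against the reading of 21.2%. For this flask, where reagent is the limiting reagent, the fraction left is 40.0%, so target and isomer together have a ceiling of 60.0% of the charge.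

But target is lost again: in Friday's run it fell from 29.7% to 7.0% between the last two readings. So I tested whether this one number was enough. The highest target reading was 46.9% of Friday's ceiling, there the whole charge, and 47.5% of Saturday's. Carrying that share over, I reckoned 28.5% for this flask.

The forecast stood higher, at 34% after 0.44 min: “formation falls to about 1.25 × target when conversion is near 0.125 M”.

The flask gave 32.1% after 0.408 min, within the forecast's margins and above my figure, so the share did not carry over.

    reagent + free catalyst ⇌ catalyst intermediate A (K = 14.9 L mol⁻¹, k = 39.3 L mol⁻¹ s⁻¹)
    catalyst intermediate B → catalyst intermediate C (k = 11.4 s⁻¹)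
    target ⇌ isomer of the product (K = 18.5, k = 0.0309 s⁻¹)
    starting material + catalyst intermediate A → catalyst intermediate B (k = 29.9 L mol⁻¹ s⁻¹)
    catalyst intermediate C → free catalyst + target (k = 5.38 s⁻¹)

In this flask, by 0.189 min half the turnover up to the longest time allowed of reagent binding free catalyst was done, and target was being made 2.80 times faster than used up, each step taken net. By 1.50 min this flask's reagent was down to 0.0264% of its charge, while target stood at 8.50% against 51.5% of isomer. Its starting material stood at 40.0% after 3.00 min, as the fraction left said. For the same flask with 0.037 M of reagent the fraction left is 85.2%; computed, that flask ended with 85.2% starting material.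

The readings stem from a simulated flask for substances that don't exist; the scatter is artificial.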